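**Retrosynthetic overview**
1. The C4 and C6 bromines of ring A sit para and ortho to OH, so they go on last by electrophilic bromination of 3-bromo-2-(2,4-dibromophenoxy)phenol. The C3 bromine is meta to OH and has to come from a carbonyl group.
2. That phenol comes from dehydrogenation of 3-bromo-2-aryloxycyclohex-2-enone, which comes from deoxybromination of the symmetric 2-aryloxycyclohexane-1,3-dione.
3. The dione comes from Dieckmann-type closure of methyl 6-aryloxy-5-oxohexanoate.
4. Key C-C bond: intermolecular Michael addition of tert-butyl 4-aryloxy-3-oxobutanoate to methyl acrylate, then loss of the CO2tBu group. The beta-keto ester comes from a crossed Claisen condensation of tert-butyl acetate with ethyl aryloxyacetate, itself made from 2,4-dibromophenol and ethyl bromoacetate.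
5. Ring order: ring B (2,4-dibromophenyl) is bought intact. Ring A is the only ring formed; it is closed in step 5 and aromatised in step 8.

Assumption: the target has no stereocentre and its diaryl ether axis rotates freely, so it is achiral. The only stereocentre on the route (in 10 and 11) is racemic, labile and erased in step 4.

**Step 1**
Reactants: 1 2,4-dibromophenol; 2 ethyl bromoacetate
Product: 4 ethyl 2-(2,4-dibromophenoxy)acetate, via potassium 2,4-dibromophenoxide 3 (not isolated)
Conditions: K2CO3 (1.5 equiv), acetone, reflux, 6 h
Reagents that add atoms: none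
Why: Williamson ether synthesis, in which K2CO3 fully deprotonates the acidic phenol (pKa about 8) and the phenoxide displaces the activated primary bromide by SN2 while the aryl bromides stay inert.

**Step 2**
Reactants: 4 ethyl 2-(2,4-dibromophenoxy)acetate; 5 tert-butyl acetate
Product: 8 tert-butyl 4-(2,4-dibromophenoxy)-3-oxobutanoate, via lithium enolate of tert-butyl acetate 6 (not isolated), via lithium enolate of the beta-keto ester 7 (not isolated)
Conditions: 5 (2.6 equiv), LiN(SiMe3)2 (2.6 equiv), THF, -78 °C, 30 min; add 4, -78 to -30 °C; AcOH quench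
Reagents that add atoms: none
Why: Crossed Claisen condensation, in which the preformed enolate of the bulky, non-self-condensing tert-butyl ester acylates the inductively activated aryloxyacetate, formation of the stabilised enolate 7 drives the reaction, and no alkyllithium is present that could exchange with the aryl bromides.

**Step 3**
Reactants: 8 tert-butyl 4-(2,4-dibromophenoxy)-3-oxobutanoate; 9 methyl acrylate
Product: 10 1-tert-butyl 5-methyl 2-[(2,4-dibromophenoxy)acetyl]pentanedioate (racemic)
Conditions: 9 (1.1 equiv), 1,8-diazabicyclo[5.4.0]undec-7-ene (DBU, 10 mol %), MeCN, 0 °C to rt, 12 h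
Reagents that add atoms: none
Why: Intermolecular Michael addition (the key fragment-joining C-C bond), in which the soft beta-keto ester enolate adds 1,4 to the acrylate under catalytic base, the more hindered mono-adduct resists a second addition, and the new stereocentre is racemic, epimerisable and removed in step 4.

**Step 4**
Reactants: 10 1-tert-butyl 5-methyl 2-[(2,4-dibromophenoxy)acetyl]pentanedioate
Product: 12 methyl 6-(2,4-dibromophenoxy)-5-oxohexanoate, via beta-keto acid 11 (not isolated)
Conditions: TFA/CH2Cl2 (1:3), rt, 3 h; evaporate; toluene, 90 °C, 1 h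
Reagents that add atoms: none
Why: Acidolysis of the tert-butyl ester (E1 loss of isobutene) leaves the methyl ester untouched, the freed beta-keto acid decarboxylates thermally through the cyclic six-membered transition state, and the twice deactivated aryl ring does not cyclise onto the ketone under these mild acid conditions.

**Step 5**
Reactants: 12 methyl 6-(2,4-dibromophenoxy)-5-oxohexanoate
Product: 14 2-(2,4-dibromophenoxy)cyclohexane-1,3-dione, via potassium enolate of the dione 13 (not isolated)
Conditions: KOtBu (2.2 equiv), THF (0.05 M), 0 °C to rt, 3 h; 1 M HCl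
Reagents that add atoms: none
Why: Dieckmann-type intramolecular Claisen condensation, in which only the enolate at the aryloxy-bearing carbon can reach the ester through a six-membered ring (all other closures would give four-membered rings) and formation of the very stable enolate 13 makes the closure irreversible.

**Step 6**
Reactants: 14 2-(2,4-dibromophenoxy)cyclohexane-1,3-dione
Product: 15 3-bromo-2-(2,4-dibromophenoxy)cyclohex-2-en-1-one
Conditions: Ph3PBr2 (1.15 equiv), Et3N (1.2 equiv), MeCN, 0 °C to rt, 6 h
Reagents that add atoms: dibromotriphenylphosphorane, BrP(Br)(c1ccccc1)(c1ccccc1)c1ccccc1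
Why: Deoxybromination of a vinylogous acid, in which the enol oxygen is activated as an oxyphosphonium group and bromide displaces Ph3PO by addition-elimination, the symmetry of 14 allows only one regioisomer, and the bromine lands on the carbon that becomes the position meta to OH.

**Step 7**
Reactants: 15 3-bromo-2-(2,4-dibromophenoxy)cyclohex-2-en-1-one
Product: 16 tert-butyl{[5-bromo-6-(2,4-dibromophenoxy)cyclohexa-1,5-dien-1-yl]oxy}dimethylsilane
Conditions: TBSOTf (1.3 equiv), Et3N (2.0 equiv), CH2Cl2, 0 °C, 1 h; cold aq NaHCO3 work-up
Reagents that add atoms: tert-butyldimethylsilyl trifluoromethanesulfonate (TBSOTf), CC(C)(C)[Si](C)(C)OS(=O)(=O)C(F)(F)F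
Why: Soft enolisation (silyl dienol ether formation), in which O-silylation acidifies the alpha-prime CH2 and Et3N removes a proton to give the 2-silyloxy-1,3-diene without any strong base, and the linear dienol ether isomer would be aromatised to the same product in step 8.

**Step 8**
Reactants: 16 tert-butyl{[5-bromo-6-(2,4-dibromophenoxy)cyclohexa-1,5-dien-1-yl]oxy}dimethylsilane
Product: 17 [3-bromo-2-(2,4-dibromophenoxy)phenoxy](tert-butyl)dimethylsilane
Conditions: 2,3-dichloro-5,6-dicyano-1,4-benzoquinone (DDQ, 1.15 equiv), toluene, rt, 2 h; filter off the hydroquinone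
Reagents that add atoms: none
Why: Dehydrogenative aromatisation, in which DDQ abstracts hydride from the electron-rich cyclohexa-1,3-diene and proton loss gives the arene, the C-Br bonds are inert to DDQ, and any material desilylated here is already 18 and converges in step 9.

**Step 9**
Reactants: 17 [3-bromo-2-(2,4-dibromophenoxy)phenoxy](tert-butyl)dimethylsilane
Product: 18 3-bromo-2-(2,4-dibromophenoxy)phenol
Conditions: Bu4NF (1.1 equiv), AcOH (1.1 equiv), THF, 0 °C, 30 min
Reagents that add atoms: none
Why: Fluoride-induced desilylation driven by the strong Si-F bond is very fast for aryl silyl ethers, and the AcOH buffer protonates the phenoxide as it forms.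

**Step 10**
Reactants: 18 3-bromo-2-(2,4-dibromophenoxy)phenol
Product: 20 3,4,6-tribromo-2-(2,4-dibromophenoxy)phenol, via para-monobrominated phenol 19 (not isolated)
Conditions: Br2 (2.1 equiv), AcOH, rt, 2 h; aq Na2S2O3 wash
Reagents that add atoms: bromine, BrBr
Why: Electrophilic aromatic bromination, in which the free OH, reinforced by the ortho/para-directing C3 bromine, sends bromine first to C4 and then to C6 (an ortho-first isomer converges on the same product), while C5 is activated only by the weaker aryloxy group and ring B is deactivated by two bromines.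

**Compound list**
1 | 2,4-dibromophenol | Oc1ccc(Br)cc1Br | starting material
2 | ethyl bromoacetate | CCOC(=O)CBr | starting material
3 | potassium 2,4-dibromophenoxide | [K+].[O-]c1ccc(Br)cc1Br | intermediate
4 | ethyl 2-(2,4-dibromophenoxy)acetate | CCOC(=O)COc1ccc(Br)cc1Br | intermediate
5 | tert-butyl acetate | CC(=O)OC(C)(C)C | starting material
6 | lithium enolate of tert-butyl acetate | [Li+].[CH2-]C(=O)OC(C)(C)C | intermediate
7 | lithium enolate of tert-butyl 4-(2,4-dibromophenoxy)-3-oxobutanoate | [Li+].CC(C)(C)OC(=O)[CH-]C(=O)COc1ccc(Br)cc1Br | intermediate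
8 | tert-butyl 4-(2,4-dibromophenoxy)-3-oxobutanoate | CC(C)(C)OC(=O)CC(=O)COc1ccc(Br)cc1Br | intermediate
9 | methyl acrylate | C=CC(=O)OC | starting material
10 | 1-tert-butyl 5-methyl 2-[(2,4-dibromophenoxy)acetyl]pentanedioate (racemic, labile centre) | COC(=O)CCC(C(=O)OC(C)(C)C)C(=O)COc1ccc(Br)cc1Br | intermediate
11 | 2-[(2,4-dibromophenoxy)acetyl]-5-methoxy-5-oxopentanoic acid (racemic, labile centre) | COC(=O)CCC(C(=O)O)C(=O)COc1ccc(Br)cc1Br | intermediate
12 | methyl 6-(2,4-dibromophenoxy)-5-oxohexanoate | COC(=O)CCCC(=O)COc1ccc(Br)cc1Br | intermediate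
13 | potassium enolate of 2-(2,4-dibromophenoxy)cyclohexane-1,3-dione | [K+].O=C1CCCC(=O)[C-]1Oc1ccc(Br)cc1Br | intermediate
14 | 2-(2,4-dibromophenoxy)cyclohexane-1,3-dione (largely enolised) | O=C1CCCC(=O)C1Oc1ccc(Br)cc1Br | intermediate
15 | 3-bromo-2-(2,4-dibromophenoxy)cyclohex-2-en-1-one | O=C1CCCC(Br)=C1Oc1ccc(Br)cc1Br | intermediate
16 | tert-butyl{[5-bromo-6-(2,4-dibromophenoxy)cyclohexa-1,5-dien-1-yl]oxy}dimethylsilane | CC(C)(C)[Si](C)(C)OC1=CCCC(Br)=C1Oc1ccc(Br)cc1Br | intermediate
17 | [3-bromo-2-(2,4-dibromophenoxy)phenoxy](tert-butyl)dimethylsilane | CC(C)(C)[Si](C)(C)Oc1cccc(Br)c1Oc1ccc(Br)cc1Br | intermediate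
18 | 3-bromo-2-(2,4-dibromophenoxy)phenol | Oc1cccc(Br)c1Oc1ccc(Br)cc1Br | intermediate
19 | 3,4-dibromo-2-(2,4-dibromophenoxy)phenol | Oc1ccc(Br)c(Br)c1Oc1ccc(Br)cc1Br | intermediate
20 | 3,4,6-tribromo-2-(2,4-dibromophenoxy)phenol (achiral) | Oc1c(Br)cc(Br)c(Br)c1Oc1ccc(Br)cc1Br | target

**Total step count:** 10. **Longest linear sequence:** 10 steps (1 to 20).

**Steps most likely to fail**

Step 8 (DDQ aromatisation). DDQ may form adducts with the silyloxydiene or strip the silyl group, and the yield may be poor. The fallback replaces hydride abstraction by halogenation and dehydrohalogenation.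
- It sets out from 16. NBS in THF at 0 °C brominates the silyl dienol ether regiospecifically at the alpha-prime carbon. This gives racemic 3,6-dibromo-2-(2,4-dibromophenoxy)cyclohex-2-en-1-one F1.
- Heating with Li2CO3 and LiBr in DMF at 110 °C eliminates HBr to 3-bromo-2-(2,4-dibromophenoxy)cyclohexa-2,5-dien-1-one F2.
- This dienone tautomerises at once to the phenol. The fallback comes back to the route at 18, so 17 and the desilylation are bypassed.

Step 5 (ring closure of the delta-keto ester). The enolate on the chain side of the ketone in 12 can start intermolecular aldol chemistry or expel the fairly good aryloxide leaving group. The fallback closes the ring before decarboxylation, while that carbon is tied up as a stabilised beta-keto ester enolate.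
- It sets out from 10. KOtBu (3 equiv) in THF at reflux, then cold dilute HCl, gives tert-butyl 3-(2,4-dibromophenoxy)-2,4-dioxocyclohexane-1-carboxylate F3.
- TFA in CH2Cl2 at rt gives 3-(2,4-dibromophenoxy)-2,4-dioxocyclohexane-1-carboxylic acid F4.
- This acid loses CO2 on warming in toluene. The fallback comes back to the route at 14.

Step 2 (crossed Claisen). Proton transfer from the enolisable ester 4 to enolate 6 can stall the acylation or lead to self-condensation of 4. The fallback replaces the ester enolate by a decarboxylative acylation through Meldrum's acid.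
- It sets out from 4. LiOH in THF/water, then HCl, gives 2-(2,4-dibromophenoxy)acetic acid F5.
- Coupling with Meldrum's acid (N,N'-dicyclohexylcarbodiimide, 4-dimethylaminopyridine, CH2Cl2, 0 °C to rt) gives 5-[2-(2,4-dibromophenoxy)-1-hydroxyethylidene]-2,2-dimethyl-1,3-dioxane-4,6-dione F6.
- Heating with tert-butanol in toluene at reflux opens and decarboxylates it. The fallback comes back to the route at 8.

**Further compounds**
F1 | step 8 | 3,6-dibromo-2-(2,4-dibromophenoxy)cyclohex-2-en-1-one (racemic) | O=C1C(Br)CCC(Br)=C1Oc1ccc(Br)cc1Br
F2 | step 8 | 3-bromo-2-(2,4-dibromophenoxy)cyclohexa-2,5-dien-1-one | O=C1C=CCC(Br)=C1Oc1ccc(Br)cc1Br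
F3 | step 5 | tert-butyl 3-(2,4-dibromophenoxy)-2,4-dioxocyclohexane-1-carboxylate (enolised, labile centres) | CC(C)(C)OC(=O)C1CCC(=O)C(Oc2ccc(Br)cc2Br)C1=O
F4 | step 5 | 3-(2,4-dibromophenoxy)-2,4-dioxocyclohexane-1-carboxylic acid (enolised, labile centres) | OC(=O)C1CCC(=O)C(Oc2ccc(Br)cc2Br)C1=O
F5 | step 2 | 2-(2,4-dibromophenoxy)acetic acid | OC(=O)COc1ccc(Br)cc1Br
F6 | step 2 | 5-[2-(2,4-dibromophenoxy)-1-hydroxyethylidene]-2,2-dimethyl-1,3-dioxane-4,6-dione | CC1(C)OC(=O)C(=C(O)COc2ccc(Br)cc2Br)C(=O)O1
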